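**Plan**

1. Retrosynthesis (carotenoid numbering): the C14–C15 single bond is cut to give a C19 alkenyl iodide (left ring + C7–C14) and a C21 terminal enyne (ε-ring + C7'–C15). The enabling feature is that this bond joins the methyl-branched C13=C14 to the unbranched, 1,2-disubstituted C15=C15', so C15=C15' can be carried as the alkyne C15≡C15' and made E by syn-hydrometalation in the same flask that forms C14–C15.
2. Left half: further cuts at C9=C10 (aldol condensation with a C5 iododienal), at C8=O (from a C7≡C8 alkyne by hydrosilylation–oxidation), at C6–C7 (Sonogashira) and at C5–O (C5–C6 epoxide isomerised to the 6-hydroxy-5(18)-methylene unit); the cyclohexane ring is that of actinol.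
3. Right half: cuts at C15≡C15' (one-carbon homologation), C11'=C12' and C9'=C10' (two Horner–Wadsworth–Emmons reactions); the cyclohexene (ε) ring is that of (R)-α-ionone, oxidised at C3'.
4. Forward order: iodide 17 (steps 1–11), enyne 28 (steps 12–19), union (step 20), removal of the three triethylsilyl helpers (step 21); no ring is formed in the route, both rings come from the chiral pool.
5. Stereochemistry: C3 from (4R)-actinol; C6 from the C3–OH-directed syn-epoxidation of C5=C6 (the C6–O bond is kept when the epoxide is isomerised); C6' from (R)-α-ionone; C3' from a CBS reduction; E-alkenes from HWE/Wittig/E1cB steps, from iodide 11 and from the syn-hydrozirconation.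

Key step: step 20

Remark: (4R,6R)-actinol (1), (E)-3-iodo-2-methylprop-2-en-1-ol (11) and enantiopure (R)-α-ionone (18) are taken as purchasable; all polyene operations are run under argon in dim light.

**Route**

Step 1
Reactants: 1 (4R,6R)-4-hydroxy-2,2,6-trimethylcyclohexan-1-one
Product: 2 (1R,5R)-4-hydrazinylidene-3,3,5-trimethylcyclohexan-1-ol
Conditions: N2H4·H2O (10 equiv), Et3N, EtOH, reflux
Reagents that add atoms: hydrazine (used as the hydrate) NN
Why: Hydrazone formation on the hindered ketone (first half of the Barton vinyl iodide synthesis) leaves the remote C3 carbinol untouched, and the α-methyl centre, which may epimerise, is destroyed in step 2.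

Step 2
Reactants: 2 (1R,5R)-4-hydrazinylidene-3,3,5-trimethylcyclohexan-1-ol
Product: 3 (1R)-4-iodo-3,5,5-trimethylcyclohex-3-en-1-ol
Conditions: I2 (2.2 equiv), 1,1,3,3-tetramethylguanidine, Et2O, 0 °C to rt; then TMG, 90 °C
Reagents that add atoms: iodine II
Why: In the Barton vinyl iodide synthesis the iodo-carbocation can lose a proton only from C5 because C1 is quaternary, so the tetrasubstituted C5=C6 iodide should be the only regioisomer, and the free alcohol is tolerated.

Step 3
Reactants: 3 (1R)-4-iodo-3,5,5-trimethylcyclohex-3-en-1-ol; 4 but-1-yne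
Product: 5 (1R)-4-(but-1-yn-1-yl)-3,5,5-trimethylcyclohex-3-en-1-ol
Conditions: PdCl2(PPh3)2 (5 mol%), CuI (10 mol%), i-Pr2NH, THF, excess 4, sealed tube, rt to 45 °C
Reagents that add atoms: none
Why: Sonogashira coupling of an alkenyl iodide with a terminal alkyne forms C6–C7 and brings in C7–C9 and C19, with the unprotected secondary alcohol tolerated.

Step 4
Reactants: 5 (1R)-4-(but-1-yn-1-yl)-3,5,5-trimethylcyclohex-3-en-1-ol
Product: 6 (1S,3S,6S)-6-(but-1-yn-1-yl)-1,5,5-trimethyl-7-oxabicyclo[4.1.0]heptan-3-ol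
Conditions: VO(acac)2 (5 mol%), t-BuOOH (1.5 equiv, decane), toluene, 0 °C to rt
Reagents that add atoms: tert-butyl hydroperoxide CC(C)(C)OO
Why: Vanadium-catalysed hydroxyl-directed epoxidation of a cyclohex-3-en-1-ol delivers oxygen from the face of the C3 hydroxyl, which should set C5 and C6 as the syn-epoxide and so the cis relation of the C3 and C6 oxygens, while the alkyne is inert.

Step 5
Reactants: 6 (1S,3S,6S)-6-(but-1-yn-1-yl)-1,5,5-trimethyl-7-oxabicyclo[4.1.0]heptan-3-ol
Product: 7 (1R,4S)-1-(but-1-yn-1-yl)-2,2-dimethyl-6-methylidenecyclohexane-1,4-diol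
Conditions: LiNEt2 (4 equiv), Et2O–hexane, 0 °C to reflux; H2O
Reagents that add atoms: none
Why: In this lithium amide syn-elimination of an epoxide to an allylic alcohol the only β-hydrogens sit on C18 and C4 (C6 carries the alkyne and the quaternary C1), so the C5–O bond must break with the C6–O stereocentre retained, and the amide should prefer the primary C18 hydrogens to give the exocyclic methylene.

Step 6
Reactants: 7 (1R,4S)-1-(but-1-yn-1-yl)-2,2-dimethyl-6-methylidenecyclohexane-1,4-diol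
Product: 9 1-[(1R,4S)-1,4-dihydroxy-2,2-dimethyl-6-methylidenecyclohexyl]butan-2-one, via Z-vinylsilane 8 (not isolated)
Conditions: [Cp*Ru(MeCN)3]PF6 (3 mol%), BnMe2SiH (1.3 equiv), acetone, 0 °C to rt; then TBAF, THF, 0 °C; H2O2, KHCO3, MeOH, rt
Reagents that add atoms: hydrogen peroxide OO
Why: Ruthenium-catalysed trans-hydrosilylation of a propargylic alcohol places silicon on the alkyne carbon distal to the hydroxyl (C8), and Tamao–Fleming oxidation of the vinylsilane then gives the C8 ketone with C7 as CH2 under non-acidic conditions that avoid a Meyer–Schuster shift, with no stereocentre touched.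

Step 7
Reactants: 9 1-[(1R,4S)-1,4-dihydroxy-2,2-dimethyl-6-methylidenecyclohexyl]butan-2-one
Product: 10 1-[(1R,4S)-2,2-dimethyl-6-methylidene-1,4-bis(triethylsilyloxy)cyclohexyl]butan-2-one
Conditions: TESOTf (3 equiv), 2,6-lutidine, CH2Cl2, −78 to −20 °C
Reagents that add atoms: triethylsilyl trifluoromethanesulfonate CC[Si](CC)(CC)OS(=O)(=O)C(F)(F)F
Why: Silyl triflate silylation caps both the secondary and the hindered tertiary hydroxyl, so that the tertiary aldolate cannot fragment by retro-aldol in step 10 and no O–H meets the organozinc in step 20.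

Step 8
Reactants: 11 (2E)-3-iodo-2-methylprop-2-en-1-ol
Product: 12 (2E)-3-iodo-2-methylprop-2-enal
Conditions: activated MnO2 (15 equiv), CH2Cl2, rt, dark
Reagents that add atoms: none
Why: Manganese dioxide oxidation of a primary allylic alcohol gives the enal with the alkene geometry retained.

Step 9
Reactants: 12 (2E)-3-iodo-2-methylprop-2-enal; 13 (triphenyl-λ5-phosphanylidene)acetaldehyde
Product: 14 (2E,4E)-5-iodo-4-methylpenta-2,4-dienal
Conditions: 13 (1.05 equiv), toluene, 60 °C, dark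
Reagents that add atoms: none
Why: Wittig olefination with a stabilised ylide should give the new C11=C12 bond as the E isomer, with the ylide held near one equivalent to avoid a second homologation.

Step 10
Reactants: 10 1-[(1R,4S)-2,2-dimethyl-6-methylidene-1,4-bis(triethylsilyloxy)cyclohexyl]butan-2-one; 14 (2E,4E)-5-iodo-4-methylpenta-2,4-dienal
Product: 15 (5E,7E)-1-[(1R,4S)-2,2-dimethyl-6-methylidene-1,4-bis(triethylsilyloxy)cyclohexyl]-4-hydroxy-8-iodo-3,7-dimethylocta-5,7-dien-2-one (mixture of C3/C4 epimers)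
Conditions: LDA (1.05 equiv), THF, −78 °C; then 14, −78 °C; sat. aq. NH4Cl
Reagents that add atoms: none
Why: Kinetic deprotonation should occur at the ethyl CH2 (C9) and not at the neopentyl-type C7, and the lithium enolate adds 1,2 to the dienal (aldol addition), the two new centres being left uncontrolled because step 11 removes them.

Step 11
Reactants: 15 (5E,7E)-1-[(1R,4S)-2,2-dimethyl-6-methylidene-1,4-bis(triethylsilyloxy)cyclohexyl]-4-hydroxy-8-iodo-3,7-dimethylocta-5,7-dien-2-one
Product: 17 (3E,5E,7E)-1-[(1R,4S)-2,2-dimethyl-6-methylidene-1,4-bis(triethylsilyloxy)cyclohexyl]-8-iodo-3,7-dimethylocta-3,5,7-trien-2-one, via mesylate 16 (not isolated)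
Conditions: MsCl, Et3N, CH2Cl2, 0 °C; then DBU, 0 °C to rt, dark
Reagents that add atoms: none
Why: Mesylation followed by E1cB elimination completes the aldol condensation and should give the conjugated 2-methyl enone as the thermodynamically preferred E isomer at C9=C10.

Step 12
Reactants: 18 (3E)-4-[(1R)-2,6,6-trimethylcyclohex-2-en-1-yl]but-3-en-2-one; 19 diethyl (cyanomethyl)phosphonate
Product: 20 (2E,4E)-3-methyl-5-[(1R)-2,6,6-trimethylcyclohex-2-en-1-yl]penta-2,4-dienenitrile
Conditions: 19, NaH, THF, 0 °C; then 18, 0 °C to rt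
Reagents that add atoms: none
Why: Horner–Wadsworth–Emmons olefination of the methyl ketone should give mainly the E isomer at C9'=C10' (the Z isomer is removed by chromatography), and the weakly basic phosphonate anion should not touch the C6' stereocentre.

Step 13
Reactants: 20 (2E,4E)-3-methyl-5-[(1R)-2,6,6-trimethylcyclohex-2-en-1-yl]penta-2,4-dienenitrile
Product: 21 (2E,4E)-3-methyl-5-[(1R)-2,6,6-trimethyl-4-oxocyclohex-2-en-1-yl]penta-2,4-dienenitrile
Conditions: t-BuOOH (70% aq., 5 equiv), Rh2(cap)4 (1 mol%), NaHCO3, CH2Cl2, rt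
Reagents that add atoms: tert-butyl hydroperoxide CC(C)(C)OO
Why: Dirhodium-catalysed allylic oxidation with tert-butyl hydroperoxide converts the ring allylic CH2 (C3') into the enone carbonyl under near-neutral radical conditions that should leave the hindered C6'–H and the dienenitrile alone.

Step 14
Reactants: 21 (2E,4E)-3-methyl-5-[(1R)-2,6,6-trimethyl-4-oxocyclohex-2-en-1-yl]penta-2,4-dienenitrile
Product: 22 (2E,4E)-5-[(1R,4R)-4-hydroxy-2,6,6-trimethylcyclohex-2-en-1-yl]-3-methylpenta-2,4-dienenitrile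
Conditions: (S)-2-methyl-CBS-oxazaborolidine (1 equiv), catecholborane, toluene, −78 °C
Reagents that add atoms: none
Why: In this CBS reduction the (S)-catalyst treats the alkene side of the enone as the large group and should deliver hydride to give the (3'R) carbinol trans to the C6' side chain, which is also the face away from the pseudo-axial C1' methyl (reagent and substrate control matched).

Step 15
Reactants: 22 (2E,4E)-5-[(1R,4R)-4-hydroxy-2,6,6-trimethylcyclohex-2-en-1-yl]-3-methylpenta-2,4-dienenitrile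
Product: 23 (2E,4E)-3-methyl-5-[(1R,4R)-2,6,6-trimethyl-4-(triethylsilyloxy)cyclohex-2-en-1-yl]penta-2,4-dienenitrile
Conditions: TESCl, imidazole, DMF, 0 °C
Reagents that add atoms: chlorotriethylsilane CC[Si](Cl)(CC)CC
Why: Silyl ether formation protects the acid-sensitive allylic alcohol from the hydride, base and Zr–H reagents that follow.

Step 16
Reactants: 23 (2E,4E)-3-methyl-5-[(1R,4R)-2,6,6-trimethyl-4-(triethylsilyloxy)cyclohex-2-en-1-yl]penta-2,4-dienenitrile
Product: 24 (2E,4E)-3-methyl-5-[(1R,4R)-2,6,6-trimethyl-4-(triethylsilyloxy)cyclohex-2-en-1-yl]penta-2,4-dienal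
Conditions: DIBAL-H (1.2 equiv), toluene, −78 °C; then wet SiO2 / aq. Rochelle salt
Reagents that add atoms: water O
Why: DIBAL-H stops at the aluminium aldimine of the conjugated nitrile, which is hydrolysed to the aldehyde on mildly acidic work-up with the alkene geometries retained.

Step 17
Reactants: 24 (2E,4E)-3-methyl-5-[(1R,4R)-2,6,6-trimethyl-4-(triethylsilyloxy)cyclohex-2-en-1-yl]penta-2,4-dienal; 25 diethyl [(2E)-3-cyano-2-methylprop-2-en-1-yl]phosphonate
Product: 26 (2E,4E,6E,8E)-3,7-dimethyl-9-[(1R,4R)-2,6,6-trimethyl-4-(triethylsilyloxy)cyclohex-2-en-1-yl]nona-2,4,6,8-tetraenenitrile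
Conditions: 25, NaH, THF, 0 °C; then 24, 0 °C to rt
Reagents that add atoms: none
Why: Vinylogous Horner–Wadsworth–Emmons olefination, the standard C15 + C5 retinoid step, should form C11'=C12' as the E alkene and mainly the E isomer at C13'=C14' (the 13'-Z isomer is removed by chromatography).

Step 18
Reactants: 26 (2E,4E,6E,8E)-3,7-dimethyl-9-[(1R,4R)-2,6,6-trimethyl-4-(triethylsilyloxy)cyclohex-2-en-1-yl]nona-2,4,6,8-tetraenenitrile
Product: 27 (2E,4E,6E,8E)-3,7-dimethyl-9-[(1R,4R)-2,6,6-trimethyl-4-(triethylsilyloxy)cyclohex-2-en-1-yl]nona-2,4,6,8-tetraenal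
Conditions: DIBAL-H (1.2 equiv), toluene, −78 °C; then wet SiO2 / aq. Rochelle salt
Reagents that add atoms: water O
Why: The same partial reduction of a conjugated nitrile through the aldimine gives the C20 aldehyde.

Step 19
Reactants: 27 (2E,4E,6E,8E)-3,7-dimethyl-9-[(1R,4R)-2,6,6-trimethyl-4-(triethylsilyloxy)cyclohex-2-en-1-yl]nona-2,4,6,8-tetraenal
Product: 28 triethyl{[(1R,4R)-4-[(1E,3E,5E,7E)-3,7-dimethyldeca-1,3,5,7-tetraen-9-yn-1-yl]-3,5,5-trimethylcyclohex-2-en-1-yl]oxy}silane
Conditions: TMSCHN2, LDA, THF, −78 to 0 °C; H2O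
Reagents that add atoms: (trimethylsilyl)diazomethane C[Si](C)(C)C=[N+]=[N-]
Why: In the Colvin rearrangement lithiated trimethylsilyldiazomethane adds to the aldehyde and, after Peterson-type loss of silanolate and nitrogen, the alkylidene carbene undergoes a 1,2-hydride shift to the terminal alkyne, a protocol suited to enals because no methanol is present to add to the intermediates.

Step 20
Reactants: 28 triethyl{[(1R,4R)-4-[(1E,3E,5E,7E)-3,7-dimethyldeca-1,3,5,7-tetraen-9-yn-1-yl]-3,5,5-trimethylcyclohex-2-en-1-yl]oxy}silane; 17 (3E,5E,7E)-1-[(1R,4S)-2,2-dimethyl-6-methylidene-1,4-bis(triethylsilyloxy)cyclohexyl]-8-iodo-3,7-dimethylocta-3,5,7-trien-2-one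
Product: 31 (3E,5E,7E,9E,11E,13E,15E,17E)-1-[(1R,4S)-2,2-dimethyl-6-methylidene-1,4-bis(triethylsilyloxy)cyclohexyl]-3,7,12,16-tetramethyl-18-[(1R,4R)-2,6,6-trimethyl-4-(triethylsilyloxy)cyclohex-2-en-1-yl]octadeca-3,5,7,9,11,13,15,17-octaen-2-one, via alkenylzirconocene 29 (not isolated), via alkenylzinc chloride 30 (not isolated)
Conditions: 28 (1.3 equiv), Cp2Zr(H)Cl (1.2 equiv), THF, rt, dark; ZnCl2 (1.3 equiv, THF), 0 °C; then 17 (1.0 equiv), Pd(PPh3)4 (5 mol%), THF, rt
Reagents that add atoms: none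
Why: The Schwartz reagent adds Zr–H syn across the terminal C15≡C15' triple bond with zirconium on the unhindered terminal carbon, zinc chloride transfers the alkenyl group to zinc, Pd(0) inserts into the C14–I bond of 17, and transmetalation with reductive elimination forms the C14–C15 single bond with retention at both alkenes. The closest known reaction type is the hydrozirconation / Zr-to-Zn transmetalation / palladium-catalysed alkenyl–alkenyl Negishi coupling used to assemble retinoid and carotenoid polyenes. No ring is closed and no stereocentre is formed; the one new stereo-element, the E geometry of C15=C15', is fixed by the syn addition, and the E geometry of C13=C14 is carried over from the iodide. The step needs chemoselectivity of Zr–H for the alkyne over the tetraene of 28 and over the C8 ketone of 17: the terminal alkyne is the only unhindered π-bond of 28, the hydride is used in deficit relative to 28 and is consumed before 17 is added, and alkenylzinc halides should not add to the hindered enone or disturb silyl ethers. Both hydroxyl-bearing ends are silylated, so no O–H can protonate the organometallic.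

Step 21
Reactants: 31 (3E,5E,7E,9E,11E,13E,15E,17E)-1-[(1R,4S)-2,2-dimethyl-6-methylidene-1,4-bis(triethylsilyloxy)cyclohexyl]-3,7,12,16-tetramethyl-18-[(1R,4R)-2,6,6-trimethyl-4-(triethylsilyloxy)cyclohex-2-en-1-yl]octadeca-3,5,7,9,11,13,15,17-octaen-2-one
Product: 32 (3E,5E,7E,9E,11E,13E,15E,17E)-1-[(1R,4S)-1,4-dihydroxy-2,2-dimethyl-6-methylidenecyclohexyl]-18-[(1R,4R)-4-hydroxy-2,6,6-trimethylcyclohex-2-en-1-yl]-3,7,12,16-tetramethyloctadeca-3,5,7,9,11,13,15,17-octaen-2-one (CNP0369437.1)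
Conditions: HF·pyridine, excess pyridine, THF, 0 °C to rt, dark
Reagents that add atoms: none
Why: Buffered fluoride desilylation should cleave the three Si–O bonds without the basicity that would cause retro-aldol or E1cB loss at the β-hydroxy ketone and without the acidity that would ionise the two allylic alcohols, so no stereocentre is disturbed.

**Compound list**

1 | (4R,6R)-4-hydroxy-2,2,6-trimethylcyclohexan-1-one (actinol) | C[C@@H]1C[C@@H](O)CC(C)(C)C1=O | starting material
2 | (1R,5R)-4-hydrazinylidene-3,3,5-trimethylcyclohexan-1-ol (C=N geometry not defined) | C[C@@H]1C[C@@H](O)CC(C)(C)C1=NN | intermediate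
3 | (1R)-4-iodo-3,5,5-trimethylcyclohex-3-en-1-ol | CC1=C(I)C(C)(C)C[C@H](O)C1 | intermediate
4 | but-1-yne | C#CCC | starting material
5 | (1R)-4-(but-1-yn-1-yl)-3,5,5-trimethylcyclohex-3-en-1-ol | CC1=C(C#CCC)C(C)(C)C[C@H](O)C1 | intermediate
6 | (1S,3S,6S)-6-(but-1-yn-1-yl)-1,5,5-trimethyl-7-oxabicyclo[4.1.0]heptan-3-ol (epoxide oxygen cis to OH) | C[C@]12C[C@@H](O)CC(C)(C)[C@]1(O2)C#CCC | intermediate
7 | (1R,4S)-1-(but-1-yn-1-yl)-2,2-dimethyl-6-methylidenecyclohexane-1,4-diol (hydroxyls cis) | C=C1C[C@@H](O)CC(C)(C)[C@]1(O)C#CCC | intermediate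
8 | (1R,4S)-1-[(1Z)-2-[benzyl(dimethyl)silyl]but-1-en-1-yl]-2,2-dimethyl-6-methylidenecyclohexane-1,4-diol | C=C1C[C@@H](O)CC(C)(C)[C@]1(O)/C=C(/CC)[Si](C)(C)Cc1ccccc1 | intermediate (not isolated)
9 | 1-[(1R,4S)-1,4-dihydroxy-2,2-dimethyl-6-methylidenecyclohexyl]butan-2-one | C=C1C[C@@H](O)CC(C)(C)[C@]1(O)CC(=O)CC | intermediate
10 | 1-[(1R,4S)-2,2-dimethyl-6-methylidene-1,4-bis(triethylsilyloxy)cyclohexyl]butan-2-one | C=C1C[C@@H](O[Si](CC)(CC)CC)CC(C)(C)[C@]1(O[Si](CC)(CC)CC)CC(=O)CC | intermediate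
11 | (2E)-3-iodo-2-methylprop-2-en-1-ol | OC/C(C)=C/I | starting material
12 | (2E)-3-iodo-2-methylprop-2-enal | O=C/C(C)=C/I | intermediate
13 | (triphenyl-λ5-phosphanylidene)acetaldehyde | O=CC=P(c1ccccc1)(c1ccccc1)c1ccccc1 | starting material
14 | (2E,4E)-5-iodo-4-methylpenta-2,4-dienal | O=C/C=C/C(C)=C/I | intermediate
15 | (5E,7E)-1-[(1R,4S)-2,2-dimethyl-6-methylidene-1,4-bis(triethylsilyloxy)cyclohexyl]-4-hydroxy-8-iodo-3,7-dimethylocta-5,7-dien-2-one (C3/C4 epimers) | C=C1C[C@@H](O[Si](CC)(CC)CC)CC(C)(C)[C@]1(O[Si](CC)(CC)CC)CC(=O)C(C)C(O)/C=C/C(C)=C/I | intermediate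
16 | 4-methanesulfonate of 15 | C=C1C[C@@H](O[Si](CC)(CC)CC)CC(C)(C)[C@]1(O[Si](CC)(CC)CC)CC(=O)C(C)C(OS(C)(=O)=O)/C=C/C(C)=C/I | intermediate (not isolated)
17 | (3E,5E,7E)-1-[(1R,4S)-2,2-dimethyl-6-methylidene-1,4-bis(triethylsilyloxy)cyclohexyl]-8-iodo-3,7-dimethylocta-3,5,7-trien-2-one | C=C1C[C@@H](O[Si](CC)(CC)CC)CC(C)(C)[C@]1(O[Si](CC)(CC)CC)CC(=O)/C(C)=C/C=C/C(C)=C/I | intermediate
18 | (3E)-4-[(1R)-2,6,6-trimethylcyclohex-2-en-1-yl]but-3-en-2-one ((R)-α-ionone) | CC(=O)/C=C/[C@H]1C(C)=CCCC1(C)C | starting material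
19 | diethyl (cyanomethyl)phosphonate | CCOP(=O)(CC#N)OCC | starting material
20 | (2E,4E)-3-methyl-5-[(1R)-2,6,6-trimethylcyclohex-2-en-1-yl]penta-2,4-dienenitrile | N#C/C=C(C)/C=C/[C@H]1C(C)=CCCC1(C)C | intermediate
21 | (2E,4E)-3-methyl-5-[(1R)-2,6,6-trimethyl-4-oxocyclohex-2-en-1-yl]penta-2,4-dienenitrile | N#C/C=C(C)/C=C/[C@H]1C(C)=CC(=O)CC1(C)C | intermediate
22 | (2E,4E)-5-[(1R,4R)-4-hydroxy-2,6,6-trimethylcyclohex-2-en-1-yl]-3-methylpenta-2,4-dienenitrile | N#C/C=C(C)/C=C/[C@H]1C(C)=C[C@H](O)CC1(C)C | intermediate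
23 | (2E,4E)-3-methyl-5-[(1R,4R)-2,6,6-trimethyl-4-(triethylsilyloxy)cyclohex-2-en-1-yl]penta-2,4-dienenitrile | N#C/C=C(C)/C=C/[C@H]1C(C)=C[C@H](O[Si](CC)(CC)CC)CC1(C)C | intermediate
24 | (2E,4E)-3-methyl-5-[(1R,4R)-2,6,6-trimethyl-4-(triethylsilyloxy)cyclohex-2-en-1-yl]penta-2,4-dienal | O=C/C=C(C)/C=C/[C@H]1C(C)=C[C@H](O[Si](CC)(CC)CC)CC1(C)C | intermediate
25 | diethyl [(2E)-3-cyano-2-methylprop-2-en-1-yl]phosphonate (E-rich commercial reagent) | CCOP(=O)(C/C(C)=C/C#N)OCC | starting material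
26 | (2E,4E,6E,8E)-3,7-dimethyl-9-[(1R,4R)-2,6,6-trimethyl-4-(triethylsilyloxy)cyclohex-2-en-1-yl]nona-2,4,6,8-tetraenenitrile | N#C/C=C(C)/C=C/C=C(C)/C=C/[C@H]1C(C)=C[C@H](O[Si](CC)(CC)CC)CC1(C)C | intermediate
27 | (2E,4E,6E,8E)-3,7-dimethyl-9-[(1R,4R)-2,6,6-trimethyl-4-(triethylsilyloxy)cyclohex-2-en-1-yl]nona-2,4,6,8-tetraenal | O=C/C=C(C)/C=C/C=C(C)/C=C/[C@H]1C(C)=C[C@H](O[Si](CC)(CC)CC)CC1(C)C | intermediate
28 | triethyl{[(1R,4R)-4-[(1E,3E,5E,7E)-3,7-dimethyldeca-1,3,5,7-tetraen-9-yn-1-yl]-3,5,5-trimethylcyclohex-2-en-1-yl]oxy}silane | C#C/C=C(C)/C=C/C=C(C)/C=C/[C@H]1C(C)=C[C@H](O[Si](CC)(CC)CC)CC1(C)C | intermediate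
29 | chlorobis(cyclopentadienyl)[(1E,3E,5E,7E,9E)-4,8-dimethyl-10-[(1R,4R)-2,6,6-trimethyl-4-(triethylsilyloxy)cyclohex-2-en-1-yl]deca-1,3,5,7,9-pentaen-1-yl]zirconium | Cl[Zr](C1C=CC=C1)(C1C=CC=C1)/C=C/C=C(C)/C=C/C=C(C)/C=C/[C@H]1C(C)=C[C@H](O[Si](CC)(CC)CC)CC1(C)C | intermediate (not isolated)
30 | chloro[(1E,3E,5E,7E,9E)-4,8-dimethyl-10-[(1R,4R)-2,6,6-trimethyl-4-(triethylsilyloxy)cyclohex-2-en-1-yl]deca-1,3,5,7,9-pentaen-1-yl]zinc | Cl[Zn]/C=C/C=C(C)/C=C/C=C(C)/C=C/[C@H]1C(C)=C[C@H](O[Si](CC)(CC)CC)CC1(C)C | intermediate (not isolated)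
31 | (3E,5E,7E,9E,11E,13E,15E,17E)-1-[(1R,4S)-2,2-dimethyl-6-methylidene-1,4-bis(triethylsilyloxy)cyclohexyl]-3,7,12,16-tetramethyl-18-[(1R,4R)-2,6,6-trimethyl-4-(triethylsilyloxy)cyclohex-2-en-1-yl]octadeca-3,5,7,9,11,13,15,17-octaen-2-one | C=C1C[C@@H](O[Si](CC)(CC)CC)CC(C)(C)[C@]1(O[Si](CC)(CC)CC)CC(=O)/C(C)=C/C=C/C(C)=C/C=C/C=C(C)/C=C/C=C(C)/C=C/[C@H]1C(C)=C[C@H](O[Si](CC)(CC)CC)CC1(C)C | intermediate
32 | (3E,5E,7E,9E,11E,13E,15E,17E)-1-[(1R,4S)-1,4-dihydroxy-2,2-dimethyl-6-methylidenecyclohexyl]-18-[(1R,4R)-4-hydroxy-2,6,6-trimethylcyclohex-2-en-1-yl]-3,7,12,16-tetramethyloctadeca-3,5,7,9,11,13,15,17-octaen-2-one (CNP0369437.1) | C=C1C[C@@H](O)CC(C)(C)[C@]1(O)CC(=O)/C(C)=C/C=C/C(C)=C/C=C/C=C(C)/C=C/C=C(C)/C=C/[C@H]1C(C)=C[C@H](O)CC1(C)C | target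

**Totals and risks**

Total step count: 21. Longest linear sequence: 11 steps (1–7, 10, 11, 20, 21, from actinol); the ε-branch is 10 steps (12–21) and the dienal branch 6 (8–11, 20, 21).

Steps most likely to fail:

Step 6. The hydrosilylation may deliver silicon to the wrong alkyne carbon next to the crowded tertiary carbinol, the hindered vinylsilane may protodesilylate instead of oxidising, or the tertiary aldol may cleave by retro-aldol during the basic peroxide treatment. The fallback carries the C8 carbonyl as a dioxolane instead of making it from an alkyne. It sets out from 3: Negishi coupling (Pd(dppf)Cl2, THF, 50 °C) with [(2-ethyl-1,3-dioxolan-2-yl)methyl]zinc bromide F2 (from 2-(bromomethyl)-2-ethyl-1,3-dioxolane and zinc dust/LiCl; 2.5 equiv, one equivalent being lost to the hydroxyl) should give (1R)-4-[(2-ethyl-1,3-dioxolan-2-yl)methyl]-3,5,5-trimethylcyclohex-3-en-1-ol F3. The vanadium-directed epoxidation of step 4 should then give (1S,3S,6R)-6-[(2-ethyl-1,3-dioxolan-2-yl)methyl]-1,5,5-trimethyl-7-oxabicyclo[4.1.0]heptan-3-ol F4. The lithium diethylamide isomerisation of step 5 should give (1R,4S)-1-[(2-ethyl-1,3-dioxolan-2-yl)methyl]-2,2-dimethyl-6-methylidenecyclohexane-1,4-diol F5; the ketal does not acidify C7–H2, but these hydrogens are now a possible competing abstraction site. Mild hydrolysis (PPTS, wet acetone, rt) releases the ketone and the route is rejoined at 9.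

Step 5. Proton abstraction may occur at the ring C4–H instead of the C18 methyl, giving the endocyclic alkene, or the amide may attack the alkynyl epoxide. The fallback replaces the epoxide detour by a Schenck ene reaction and sets out from 5. Singlet oxygen (O2, hν, tetraphenylporphyrin, CH2Cl2, −20 °C) can abstract allylic hydrogen only from C18 or C4, so oxygen must bond to C6, and hydrogen bonding to the C3 hydroxyl should steer it to the syn face. This should give (1S,4R)-4-(but-1-yn-1-yl)-4-hydroperoxy-3,3-dimethyl-5-methylidenecyclohexan-1-ol F1, which triphenylphosphine reduces to the diol; the route is rejoined at 7.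

Step 20. Hydrozirconation of the polyenyne may be incomplete or unselective, unconsumed Zr–H may reduce the C8 ketone, the alkenylzinc may be protonated, or alkene geometry may erode. The fallback sets C15=C15' by a Takai–Utimoto olefination instead of a hydrometalation and sets out from 27. CrCl2, LiI and Cl2CHBpin in THF at rt should give 2-[(1E,3E,5E,7E,9E)-4,8-dimethyl-10-[(1R,4R)-2,6,6-trimethyl-4-(triethylsilyloxy)cyclohex-2-en-1-yl]deca-1,3,5,7,9-pentaen-1-yl]-4,4,5,5-tetramethyl-1,3,2-dioxaborolane F6. Suzuki–Miyaura coupling of F6 with 17 (Pd(PPh3)4, aq. K3PO4, THF, rt, dark) rejoins the route at 31.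

**Further compounds**

F1 | step 5 | (1S,4R)-4-(but-1-yn-1-yl)-4-hydroperoxy-3,3-dimethyl-5-methylidenecyclohexan-1-ol | C=C1C[C@@H](O)CC(C)(C)[C@]1(OO)C#CCC
F2 | step 6 | [(2-ethyl-1,3-dioxolan-2-yl)methyl]zinc bromide | CCC1(C[Zn]Br)OCCO1
F3 | step 6 | (1R)-4-[(2-ethyl-1,3-dioxolan-2-yl)methyl]-3,5,5-trimethylcyclohex-3-en-1-ol | CC1=C(CC2(CC)OCCO2)C(C)(C)C[C@H](O)C1
F4 | step 6 | (1S,3S,6R)-6-[(2-ethyl-1,3-dioxolan-2-yl)methyl]-1,5,5-trimethyl-7-oxabicyclo[4.1.0]heptan-3-ol | C[C@]12C[C@@H](O)CC(C)(C)[C@]1(O2)CC1(CC)OCCO1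
F5 | step 6 | (1R,4S)-1-[(2-ethyl-1,3-dioxolan-2-yl)methyl]-2,2-dimethyl-6-methylidenecyclohexane-1,4-diol | C=C1C[C@@H](O)CC(C)(C)[C@]1(O)CC1(CC)OCCO1
F6 | step 20 | 2-[(1E,3E,5E,7E,9E)-4,8-dimethyl-10-[(1R,4R)-2,6,6-trimethyl-4-(triethylsilyloxy)cyclohex-2-en-1-yl]deca-1,3,5,7,9-pentaen-1-yl]-4,4,5,5-tetramethyl-1,3,2-dioxaborolane | CC1(C)OB(/C=C/C=C(C)/C=C/C=C(C)/C=C/[C@H]2C(C)=C[C@H](O[Si](CC)(CC)CC)CC2(C)C)OC1(C)C
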